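**Plan**
- Retrosynthesis: remove the C3 silyl ether; open the O–C8 bond of the 2,5-dihydrofuran ring (O–C8–C7=C6–C5) to its cycloisomer, a C5-hydroxy C6=C7=C8 allene; cut C8–C9 as the anti-SN2' union of a C6-ethynyl C5–C6 epoxide (C11 ring fragment 9) with a C14 pentaenylboronate (18); cut C11=C12 of 18 into C10 dialdehyde 15 and a C4 borylphosphonate.
- Enabling feature: an ether oxygen on C5 flanked by C6=C7, with a stereocentre at C8, is what an α-allenol gives on 5-endo cyclisation, and that allenol is what a C5–C6 epoxide carrying an alkyne on C6 gives on SN2' opening. The C6–O bond, absent from the target, is made on purpose to relay configuration to C8 and is cleaved in the key step.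
- Forward: the six-membered ring comes from actinol and the epoxide is added in step 5; the chain is assembled separately; the key coupling gives the open allenol; the dihydrofuran ring closes in the penultimate step; desilylation ends the route.
- Stereochemistry: C3 from (4R,6R)-actinol; C5 and the relay centre C6 from Sharpless epoxidation; the allene axis from anti-SN2' coupling; C8 from axis-to-centre transfer; C9=C10 from syn-borylcupration; C11=C12 from the Horner–Wadsworth–Emmons step; the remaining alkenes from 15.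

Key step: step 14

Remark: carotenoid numbering is used (ring C1–C6 with C1 gem-dimethyl, C3 carbinol, C5 methyl-bearing; chain C7–C15, then C15'–C12' with C12' = CH2OH). (4R,6R)-Actinol 1 and dialdehyde 15 are taken as commercial industrial carotenoid intermediates.

**Ring fragment**

Step 1
Reactants: 1 (4R,6R)-4-hydroxy-2,2,6-trimethylcyclohexan-1-one
Product: 2 (4R,6R)-4-[(tert-butyldimethylsilyl)oxy]-2,2,6-trimethylcyclohexan-1-one
Conditions: TBSCl, imidazole, DMF, rt
Reagents that add atoms: tert-butyldimethylsilyl chloride, CC(C)(C)[Si](C)(C)Cl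
Why: Imidazole-promoted silyl ether formation masks the C3 hydroxyl for the enolisation, hydride and titanium steps and touches no stereocentre.

Step 2
Reactants: 2 (4R,6R)-4-[(tert-butyldimethylsilyl)oxy]-2,2,6-trimethylcyclohexan-1-one
Product: 4 (4R)-4-[(tert-butyldimethylsilyl)oxy]-2,6,6-trimethylcyclohex-1-en-1-yl trifluoromethanesulfonate, via lithium enolate 3 (not isolated)
Conditions: LiN(iPr)2, THF, −78 °C; PhNTf2, −78 to 0 °C
Reagents that add atoms: N-phenylbis(trifluoromethanesulfonimide), O=S(=O)(N(c1ccccc1)S(=O)(=O)C(F)(F)F)C(F)(F)F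
Why: The ketone has one enolisable position, so a single enolate should form and be O-triflated (enol triflate formation); the methyl-bearing α-centre is erased on purpose and the carbinol centre is kept.

Step 3
Reactants: 4 (4R)-4-[(tert-butyldimethylsilyl)oxy]-2,6,6-trimethylcyclohex-1-en-1-yl trifluoromethanesulfonate
Product: 5 methyl (4R)-4-[(tert-butyldimethylsilyl)oxy]-2,6,6-trimethylcyclohex-1-ene-1-carboxylate
Conditions: Pd(OAc)2 (5 mol %), PPh3, Et3N, CO (1 atm), MeOH–DMF, 70 °C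
Reagents that add atoms: carbon monoxide, [C-]#[O+]; methanol, CO
Why: Palladium-catalysed methoxycarbonylation of the vinyl triflate (oxidative addition, CO insertion, methanolysis) installs C7 at the ester level.

Step 4
Reactants: 5 methyl (4R)-4-[(tert-butyldimethylsilyl)oxy]-2,6,6-trimethylcyclohex-1-ene-1-carboxylate
Product: 6 [(4R)-4-[(tert-butyldimethylsilyl)oxy]-2,6,6-trimethylcyclohex-1-en-1-yl]methanol
Conditions: iBu2AlH, CH2Cl2, −78 to 0 °C
Reagents that add atoms: none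
Why: 1,2-Reduction of the conjugated ester by the aluminium hydride should give the allylic alcohol needed to direct the epoxidation.

Step 5
Reactants: 6 [(4R)-4-[(tert-butyldimethylsilyl)oxy]-2,6,6-trimethylcyclohex-1-en-1-yl]methanol
Product: 7 [(1R,4S,6R)-4-[(tert-butyldimethylsilyl)oxy]-2,2,6-trimethyl-7-oxabicyclo[4.1.0]heptan-1-yl]methanol
Conditions: Ti(OiPr)4, D-(−)-diethyl tartrate, tBuOOH, 4 Å molecular sieves, CH2Cl2, −20 °C
Reagents that add atoms: tert-butyl hydroperoxide, CC(C)(C)OO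
Why: Sharpless asymmetric epoxidation: the D-(−)-tartrate titanium complex should deliver oxygen to the alkene face anti to the C3 silyloxy group (reagent control), setting C5 (R, never touched again) and the relay centre C6 together.

Step 6
Reactants: 7 [(1R,4S,6R)-4-[(tert-butyldimethylsilyl)oxy]-2,2,6-trimethyl-7-oxabicyclo[4.1.0]heptan-1-yl]methanol
Product: 8 (1S,4S,6R)-4-[(tert-butyldimethylsilyl)oxy]-2,2,6-trimethyl-7-oxabicyclo[4.1.0]heptane-1-carbaldehyde
Conditions: nPr4NRuO4 (5 mol %), N-methylmorpholine N-oxide, 4 Å molecular sieves, CH2Cl2, rt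
Reagents that add atoms: none
Why: Ley–Griffith oxidation is neutral and should leave the tetrasubstituted epoxide and the silyl ether intact; the α-carbon is quaternary, so no epimerisation is possible.

Step 7
Reactants: 8 (1S,4S,6R)-4-[(tert-butyldimethylsilyl)oxy]-2,2,6-trimethyl-7-oxabicyclo[4.1.0]heptane-1-carbaldehyde
Product: 9 (1R,4S,6R)-4-[(tert-butyldimethylsilyl)oxy]-1-ethynyl-2,2,6-trimethyl-7-oxabicyclo[4.1.0]heptane
Conditions: dimethyl (1-diazo-2-oxopropyl)phosphonate, K2CO3, MeOH, 0 °C to rt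
Reagents that add atoms: dimethyl (1-diazo-2-oxopropyl)phosphonate, COP(=O)(OC)C(=[N+]=[N-])C(C)=O
Why: Seyferth–Gilbert homologation with the Ohira–Bestmann reagent should turn the non-enolisable aldehyde into the terminal alkyne (C8) under mild base that the epoxide tolerates.

**Chain fragment**

Step 8
Reactants: 10 ethyl but-2-ynoate
Product: 11 ethyl (2Z)-3-(4,4,5,5-tetramethyl-1,3,2-dioxaborolan-2-yl)but-2-enoate
Conditions: CuCl (3 mol %), Xantphos (3 mol %), NaOtBu (6 mol %), B2pin2, MeOH (2 equiv), THF, rt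
Reagents that add atoms: bis(pinacolato)diboron, CC1(C)OB(OC1(C)C)B1OC(C)(C)C(C)(C)O1
Why: Copper-catalysed β-borylation of the ynoate (syn borylcupration, then protonation) should place boron on the methyl-bearing carbon C9 with hydrogen cis to it, which fixes the C9=C10 geometry.

Step 9
Reactants: 11 ethyl (2Z)-3-(4,4,5,5-tetramethyl-1,3,2-dioxaborolan-2-yl)but-2-enoate
Product: 12 (2Z)-3-(4,4,5,5-tetramethyl-1,3,2-dioxaborolan-2-yl)but-2-en-1-ol
Conditions: iBu2AlH, CH2Cl2, −78 °C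
Reagents that add atoms: none
Why: 1,2-Reduction of the enoate at low temperature should spare the pinacol boronate; the hydroxymethyl group is trans to boron, so no cyclic borinate can form.

Step 10
Reactants: 12 (2Z)-3-(4,4,5,5-tetramethyl-1,3,2-dioxaborolan-2-yl)but-2-en-1-ol
Product: 13 2-[(2Z)-4-bromobut-2-en-2-yl]-4,4,5,5-tetramethyl-1,3,2-dioxaborolane
Conditions: CBr4, PPh3, CH2Cl2, 0 °C
Reagents that add atoms: tetrabromomethane, BrC(Br)(Br)Br
Why: Appel bromination at the primary allylic carbon under neutral conditions should leave the alkenylboronate and its geometry untouched.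

Step 11
Reactants: 13 2-[(2Z)-4-bromobut-2-en-2-yl]-4,4,5,5-tetramethyl-1,3,2-dioxaborolane
Product: 14 diethyl [(2Z)-3-(4,4,5,5-tetramethyl-1,3,2-dioxaborolan-2-yl)but-2-en-1-yl]phosphonate
Conditions: P(OEt)3 (neat), 110 °C
Reagents that add atoms: triethyl phosphite, CCOP(OCC)OCC
Why: Michaelis–Arbuzov reaction at the unhindered primary allylic bromide; attack at the boron-bearing tertiary terminus (SN2') is sterically disfavoured.

Step 12
Reactants: 14 diethyl [(2Z)-3-(4,4,5,5-tetramethyl-1,3,2-dioxaborolan-2-yl)but-2-en-1-yl]phosphonate; 15 (2E,4E,6E)-2,7-dimethylocta-2,4,6-trienedial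
Product: 17 (2E,4E,6E,8E,10Z)-2,7-dimethyl-11-(4,4,5,5-tetramethyl-1,3,2-dioxaborolan-2-yl)dodeca-2,4,6,8,10-pentaenal, via phosphonate carbanion 16 (not isolated)
Conditions: NaN(SiMe3)2, THF, −78 °C; then added to 15 (1.5 equiv), −78 to 0 °C
Reagents that add atoms: none
Why: Horner–Wadsworth–Emmons olefination with an allylic phosphonate anion should form C11=C12 with E selectivity; excess symmetric dialdehyde and the lower electrophilicity of the extended polyenal favour mono-olefination.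

Step 13
Reactants: 17 (2E,4E,6E,8E,10Z)-2,7-dimethyl-11-(4,4,5,5-tetramethyl-1,3,2-dioxaborolan-2-yl)dodeca-2,4,6,8,10-pentaenal
Product: 18 (2E,4E,6E,8E,10Z)-2,7-dimethyl-11-(4,4,5,5-tetramethyl-1,3,2-dioxaborolan-2-yl)dodeca-2,4,6,8,10-pentaen-1-ol
Conditions: NaBH4, MeOH–THF, 0 °C
Reagents that add atoms: none
Why: Borohydride 1,2-reduction of the polyenal should give the C12' alcohol without affecting the boronate or the alkene geometries.

**Union and completion**

Step 14
Reactants: 9 (1R,4S,6R)-4-[(tert-butyldimethylsilyl)oxy]-1-ethynyl-2,2,6-trimethyl-7-oxabicyclo[4.1.0]heptane; 18 (2E,4E,6E,8E,10Z)-2,7-dimethyl-11-(4,4,5,5-tetramethyl-1,3,2-dioxaborolan-2-yl)dodeca-2,4,6,8,10-pentaen-1-ol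
Product: 20 (3S,5R,6R)-allenol (2E,4E,6E,8E,10E)-13-[(2R,4S)-4-[(tert-butyldimethylsilyl)oxy]-2-hydroxy-2,6,6-trimethylcyclohexylidene]-2,7,11-trimethyltrideca-2,4,6,8,10,12-hexaen-1-ol (allene axis Ra), via allenylpalladium alkoxide 19 (not isolated)
Conditions: Pd(PPh3)4 (5 mol %), K3PO4 (1 equiv), THF–H2O 10:1, degassed, dark, 40 °C
Reagents that add atoms: none
Why: Zerovalent palladium attacks the terminal alkyne carbon C8 anti to the C6–O bond of the propargylic epoxide (SN2' oxidative addition) and opens the three-membered ring to the σ-allenylpalladium alkoxide 19; the alkoxide or hydroxide so generated activates the boronate for transmetalation, and reductive elimination with retention forms the C8–C9 bond. The closest known reaction type is the palladium-catalysed anti-SN2' coupling of propargylic oxiranes and propargylic carbonates with aryl- and alkenylboron reagents to give 2,3-allenols and vinylallenes. No ring is closed; the epoxide, a ring the target does not contain, is opened, and its unbroken C5–O bond becomes the future ring oxygen. The new stereogenic element is the C6=C7=C8 axis: the anti pathway translates the C6 configuration from step 5 into the (6R) axis, with the polyenyl group on the face opposite to the C5 oxygen, that is, on the side of the C5 methyl group. The step needs allenyl rather than propargyl coupling, secured by the quaternary C6 and the unsubstituted C8, and anti stereospecificity, secured by the rigid epoxide that holds the C6–O bond in line with one alkyne π bond; the C9=C10 geometry of 18 is carried over by stereoretentive transmetalation. The mild aqueous conditions should leave the silyl ether, the free primary alcohol and the pentaene untouched.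

Step 15
Reactants: 20 (3S,5R,6R)-allenol (2E,4E,6E,8E,10E)-13-[(2R,4S)-4-[(tert-butyldimethylsilyl)oxy]-2-hydroxy-2,6,6-trimethylcyclohexylidene]-2,7,11-trimethyltrideca-2,4,6,8,10,12-hexaen-1-ol
Product: 21 (2E,4E,6E,8E,10E)-11-[(2S,6S,7aR)-6-[(tert-butyldimethylsilyl)oxy]-4,4,7a-trimethyl-2,4,5,6,7,7a-hexahydro-1-benzofuran-2-yl]-2,7-dimethyldodeca-2,4,6,8,10-pentaen-1-ol
Conditions: Ph3PAuNTf2 (2 mol %), THF, −20 to 0 °C, dark
Reagents that add atoms: none
Why: Gold-catalysed cycloisomerisation of an α-hydroxyallene: monovalent gold activates the C7=C8 bond, the C5 hydroxyl adds anti to gold at C8 in a 5-endo closure of the dihydrofuran ring, and protodeauration follows, so the allene axis is transferred to the C8 centre with the polyenyl group staying on the face of the C5 methyl group, which is the (8S) configuration.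

Step 16
Reactants: 21 (2E,4E,6E,8E,10E)-11-[(2S,6S,7aR)-6-[(tert-butyldimethylsilyl)oxy]-4,4,7a-trimethyl-2,4,5,6,7,7a-hexahydro-1-benzofuran-2-yl]-2,7-dimethyldodeca-2,4,6,8,10-pentaen-1-ol
Product: 22 (2E,4E,6E,8E,10E)-11-[(2S,6S,7aR)-6-hydroxy-4,4,7a-trimethyl-2,4,5,6,7,7a-hexahydro-1-benzofuran-2-yl]-2,7-dimethyldodeca-2,4,6,8,10-pentaen-1-ol
Conditions: Bu4NF, THF, 0 °C to rt
Reagents that add atoms: none
Why: Fluoride desilylation under basic, non-acidic conditions should free the C3 hydroxyl without ionising the doubly allylic C8–O bond or isomerising the polyene.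

**Compound list**
1 | (4R,6R)-4-hydroxy-2,2,6-trimethylcyclohexan-1-one | CC1(C)C[C@H](O)C[C@@H](C)C1=O | starting material
2 | (4R,6R)-4-[(tert-butyldimethylsilyl)oxy]-2,2,6-trimethylcyclohexan-1-one | CC1(C)C[C@H](O[Si](C)(C)C(C)(C)C)C[C@@H](C)C1=O | intermediate
3 | lithium (4R)-4-[(tert-butyldimethylsilyl)oxy]-2,6,6-trimethylcyclohex-1-en-1-olate | CC1(C)C[C@H](O[Si](C)(C)C(C)(C)C)CC(C)=C1[O-].[Li+] | intermediate (not isolated)
4 | (4R)-4-[(tert-butyldimethylsilyl)oxy]-2,6,6-trimethylcyclohex-1-en-1-yl trifluoromethanesulfonate | CC1(C)C[C@H](O[Si](C)(C)C(C)(C)C)CC(C)=C1OS(=O)(=O)C(F)(F)F | intermediate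
5 | methyl (4R)-4-[(tert-butyldimethylsilyl)oxy]-2,6,6-trimethylcyclohex-1-ene-1-carboxylate | CC1(C)C[C@H](O[Si](C)(C)C(C)(C)C)CC(C)=C1C(=O)OC | intermediate
6 | [(4R)-4-[(tert-butyldimethylsilyl)oxy]-2,6,6-trimethylcyclohex-1-en-1-yl]methanol | CC1(C)C[C@H](O[Si](C)(C)C(C)(C)C)CC(C)=C1CO | intermediate
7 | [(1R,4S,6R)-4-[(tert-butyldimethylsilyl)oxy]-2,2,6-trimethyl-7-oxabicyclo[4.1.0]heptan-1-yl]methanol | CC1(C)C[C@H](O[Si](C)(C)C(C)(C)C)C[C@@]2(C)O[C@@]12CO | intermediate
8 | (1S,4S,6R)-4-[(tert-butyldimethylsilyl)oxy]-2,2,6-trimethyl-7-oxabicyclo[4.1.0]heptane-1-carbaldehyde | CC1(C)C[C@H](O[Si](C)(C)C(C)(C)C)C[C@@]2(C)O[C@@]12C=O | intermediate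
9 | (1R,4S,6R)-4-[(tert-butyldimethylsilyl)oxy]-1-ethynyl-2,2,6-trimethyl-7-oxabicyclo[4.1.0]heptane | CC1(C)C[C@H](O[Si](C)(C)C(C)(C)C)C[C@@]2(C)O[C@@]12C#C | intermediate
10 | ethyl but-2-ynoate | CC#CC(=O)OCC | starting material
11 | ethyl (2Z)-3-(4,4,5,5-tetramethyl-1,3,2-dioxaborolan-2-yl)but-2-enoate | CC1(C)OB(OC1(C)C)/C(C)=C/C(=O)OCC | intermediate
12 | (2Z)-3-(4,4,5,5-tetramethyl-1,3,2-dioxaborolan-2-yl)but-2-en-1-ol | CC1(C)OB(OC1(C)C)/C(C)=C/CO | intermediate
13 | 2-[(2Z)-4-bromobut-2-en-2-yl]-4,4,5,5-tetramethyl-1,3,2-dioxaborolane | CC1(C)OB(OC1(C)C)/C(C)=C/CBr | intermediate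
14 | diethyl [(2Z)-3-(4,4,5,5-tetramethyl-1,3,2-dioxaborolan-2-yl)but-2-en-1-yl]phosphonate | CC1(C)OB(OC1(C)C)/C(C)=C/CP(=O)(OCC)OCC | intermediate
15 | (2E,4E,6E)-2,7-dimethylocta-2,4,6-trienedial | O=C/C(C)=C/C=C/C=C(\C)C=O | starting material
16 | sodium salt of the α-carbanion of phosphonate 14 | CC1(C)OB(OC1(C)C)/C(C)=C/[CH-]P(=O)(OCC)OCC.[Na+] | intermediate (not isolated)
17 | (2E,4E,6E,8E,10Z)-2,7-dimethyl-11-(4,4,5,5-tetramethyl-1,3,2-dioxaborolan-2-yl)dodeca-2,4,6,8,10-pentaenal | CC1(C)OB(OC1(C)C)/C(C)=C/C=C/C(C)=C/C=C/C=C(\C)C=O | intermediate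
18 | (2E,4E,6E,8E,10Z)-2,7-dimethyl-11-(4,4,5,5-tetramethyl-1,3,2-dioxaborolan-2-yl)dodeca-2,4,6,8,10-pentaen-1-ol | CC1(C)OB(OC1(C)C)/C(C)=C/C=C/C(C)=C/C=C/C=C(\C)CO | intermediate
19 | σ-allenylpalladium alkoxide: bis(triphenylphosphine)palladium bound at C8 anti to the C5 alkoxide, drawn as the zwitterion | CC1(C)C[C@H](O[Si](C)(C)C(C)(C)C)C[C@@](C)([O-])C1=[C@]=C([H])[Pd-]([P+](c2ccccc2)(c2ccccc2)c2ccccc2)[P+](c2ccccc2)(c2ccccc2)c2ccccc2 | intermediate (not isolated)
20 | (2E,4E,6E,8E,10E)-13-[(2R,4S)-4-[(tert-butyldimethylsilyl)oxy]-2-hydroxy-2,6,6-trimethylcyclohexylidene]-2,7,11-trimethyltrideca-2,4,6,8,10,12-hexaen-1-ol, allene axis Ra (carotenoid descriptors 3S,5R,6R) | CC1(C)C[C@H](O[Si](C)(C)C(C)(C)C)C[C@@](C)(O)C1=[C@]=C([H])/C(C)=C/C=C/C(C)=C/C=C/C=C(\C)CO | intermediate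
21 | (2E,4E,6E,8E,10E)-11-[(2S,6S,7aR)-6-[(tert-butyldimethylsilyl)oxy]-4,4,7a-trimethyl-2,4,5,6,7,7a-hexahydro-1-benzofuran-2-yl]-2,7-dimethyldodeca-2,4,6,8,10-pentaen-1-ol | CC(/C=C/C=C(\C)[C@@H]1C=C2C(C)(C)C[C@H](O[Si](C)(C)C(C)(C)C)C[C@@]2(C)O1)=C\C=C\C=C(/C)CO | intermediate
22 | (2E,4E,6E,8E,10E)-11-[(2S,6S,7aR)-6-hydroxy-4,4,7a-trimethyl-2,4,5,6,7,7a-hexahydro-1-benzofuran-2-yl]-2,7-dimethyldodeca-2,4,6,8,10-pentaen-1-ol, i.e. (3S,5R,8S)-5,8-epoxy-5,8-dihydro-12'-apo-β-carotene-3,12'-diol | CC(/C=C/C=C(\C)[C@@H]1C=C2C(C)(C)C[C@H](O)C[C@@]2(C)O1)=C\C=C\C=C(/C)CO | target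

**Count**
Total steps: 16. Longest linear sequence: 10 steps (steps 1–7, then 14–16); the chain branch is 6 steps (8–13).

**Steps most likely to fail, with fallbacks**

Step 14. The σ-allenylpalladium intermediate may epimerise before transmetalation (erosion of the anti relationship), or the polyenylboronate may protodeboronate faster than it transmetalates. The fallback makes the same C8–C9 bond at the alkyne level and generates the allene afterwards. It sets out from 18 and 9. Boronate 18 is converted with retention (N-iodosuccinimide, MeCN, 0 °C, dark) into (2E,4E,6E,8E,10E)-11-iodo-2,7-dimethyldodeca-2,4,6,8,10-pentaen-1-ol F1. F1 is joined to alkyne 9 by Sonogashira coupling (Pd(PPh3)4, CuI, iPr2NH, THF, rt) to give the epoxy enyne (2E,4E,6E,8E,10E)-13-[(1R,4S,6R)-4-[(tert-butyldimethylsilyl)oxy]-2,2,6-trimethyl-7-oxabicyclo[4.1.0]heptan-1-yl]-2,7,11-trimethyltrideca-2,4,6,8,10-pentaen-12-yn-1-ol F2. F2 is then reduced with iBu2AlH (CH2Cl2, 0 °C): aluminium bound to the epoxide oxygen should deliver hydride to C8 on the oxygen face (syn-SN2'), which leaves the polyenyl group anti to oxygen. The route is rejoined at allenol 20.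

Step 15. Gold may open the allene to a polyene-stabilised cation before the hydroxyl adds, or ionise the doubly allylic C8–O bond of the product; either process would lose the axis-to-centre transfer and epimerise C8. The fallback moves the ring closure ahead of chain extension, where no polyene is present. It sets out from 9 and 12. Under the conditions of step 14 they should give the short allenol (2E)-5-[(2R,4S)-4-[(tert-butyldimethylsilyl)oxy]-2-hydroxy-2,6,6-trimethylcyclohexylidene]-3-methylpenta-2,4-dien-1-ol F3. F3 is cycloisomerised (Ph3PAuNTf2, THF, 0 °C) to (2E)-3-[(2S,6S,7aR)-6-[(tert-butyldimethylsilyl)oxy]-4,4,7a-trimethyl-2,4,5,6,7,7a-hexahydro-1-benzofuran-2-yl]but-2-en-1-ol F4. The chain is then built as in steps 10–13: CBr4/PPh3 gives (2S,6S,7aR)-2-[(2E)-4-bromobut-2-en-2-yl]-6-[(tert-butyldimethylsilyl)oxy]-4,4,7a-trimethyl-2,4,5,6,7,7a-hexahydro-1-benzofuran F5; P(OEt)3 gives diethyl [(2E)-3-[(2S,6S,7aR)-6-[(tert-butyldimethylsilyl)oxy]-4,4,7a-trimethyl-2,4,5,6,7,7a-hexahydro-1-benzofuran-2-yl]but-2-en-1-yl]phosphonate F6; NaN(SiMe3)2 and dialdehyde 15 give (2E,4E,6E,8E,10E)-11-[(2S,6S,7aR)-6-[(tert-butyldimethylsilyl)oxy]-4,4,7a-trimethyl-2,4,5,6,7,7a-hexahydro-1-benzofuran-2-yl]-2,7-dimethyldodeca-2,4,6,8,10-pentaenal F7. NaBH4 reduction of F7 rejoins the route at 21.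

Step 12. The amide base may add to boron, the delocalised anion may react at its boron-bearing terminus, double olefination of the dialdehyde may compete, or E selectivity at C11=C12 may be poor. The fallback avoids both the dialdehyde and the unstabilised phosphonate by growing the chain from the boron end with ester-stabilised phosphonates. It sets out from 12. MnO2 (CH2Cl2, rt) gives (2Z)-3-(4,4,5,5-tetramethyl-1,3,2-dioxaborolan-2-yl)but-2-enal F8. Olefination with ethyl (2E)-4-(diethoxyphosphoryl)-3-methylbut-2-enoate (NaN(SiMe3)2, THF, −78 to 0 °C) gives ethyl (2E,4E,6Z)-3-methyl-7-(4,4,5,5-tetramethyl-1,3,2-dioxaborolan-2-yl)octa-2,4,6-trienoate F9. iBu2AlH gives (2E,4E,6Z)-3-methyl-7-(4,4,5,5-tetramethyl-1,3,2-dioxaborolan-2-yl)octa-2,4,6-trien-1-ol F10, and MnO2 gives (2E,4E,6Z)-3-methyl-7-(4,4,5,5-tetramethyl-1,3,2-dioxaborolan-2-yl)octa-2,4,6-trienal F11. A second olefination with ethyl (2E)-4-(diethoxyphosphoryl)-2-methylbut-2-enoate gives ethyl (2E,4E,6E,8E,10Z)-2,7-dimethyl-11-(4,4,5,5-tetramethyl-1,3,2-dioxaborolan-2-yl)dodeca-2,4,6,8,10-pentaenoate F12. iBu2AlH reduction of F12 rejoins the route at 18.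

**Further compounds**
F1 | step 14 | (2E,4E,6E,8E,10E)-11-iodo-2,7-dimethyldodeca-2,4,6,8,10-pentaen-1-ol | I/C(C)=C/C=C/C(C)=C/C=C/C=C(\C)CO
F2 | step 14 | (2E,4E,6E,8E,10E)-13-[(1R,4S,6R)-4-[(tert-butyldimethylsilyl)oxy]-2,2,6-trimethyl-7-oxabicyclo[4.1.0]heptan-1-yl]-2,7,11-trimethyltrideca-2,4,6,8,10-pentaen-12-yn-1-ol | CC1(C)C[C@H](O[Si](C)(C)C(C)(C)C)C[C@@]2(C)O[C@@]12C#C/C(C)=C/C=C/C(C)=C/C=C/C=C(\C)CO
F3 | step 15 | (2E)-5-[(2R,4S)-4-[(tert-butyldimethylsilyl)oxy]-2-hydroxy-2,6,6-trimethylcyclohexylidene]-3-methylpenta-2,4-dien-1-ol, allene axis Ra | CC1(C)C[C@H](O[Si](C)(C)C(C)(C)C)C[C@@](C)(O)C1=[C@]=C([H])/C(C)=C/CO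
F4 | step 15 | (2E)-3-[(2S,6S,7aR)-6-[(tert-butyldimethylsilyl)oxy]-4,4,7a-trimethyl-2,4,5,6,7,7a-hexahydro-1-benzofuran-2-yl]but-2-en-1-ol | OC/C=C(\C)[C@@H]1C=C2C(C)(C)C[C@H](O[Si](C)(C)C(C)(C)C)C[C@@]2(C)O1
F5 | step 15 | (2S,6S,7aR)-2-[(2E)-4-bromobut-2-en-2-yl]-6-[(tert-butyldimethylsilyl)oxy]-4,4,7a-trimethyl-2,4,5,6,7,7a-hexahydro-1-benzofuran | BrC/C=C(\C)[C@@H]1C=C2C(C)(C)C[C@H](O[Si](C)(C)C(C)(C)C)C[C@@]2(C)O1
F6 | step 15 | diethyl [(2E)-3-[(2S,6S,7aR)-6-[(tert-butyldimethylsilyl)oxy]-4,4,7a-trimethyl-2,4,5,6,7,7a-hexahydro-1-benzofuran-2-yl]but-2-en-1-yl]phosphonate | CCOP(=O)(OCC)C/C=C(\C)[C@@H]1C=C2C(C)(C)C[C@H](O[Si](C)(C)C(C)(C)C)C[C@@]2(C)O1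
F7 | step 15 | (2E,4E,6E,8E,10E)-11-[(2S,6S,7aR)-6-[(tert-butyldimethylsilyl)oxy]-4,4,7a-trimethyl-2,4,5,6,7,7a-hexahydro-1-benzofuran-2-yl]-2,7-dimethyldodeca-2,4,6,8,10-pentaenal | CC(/C=C/C=C(\C)[C@@H]1C=C2C(C)(C)C[C@H](O[Si](C)(C)C(C)(C)C)C[C@@]2(C)O1)=C\C=C\C=C(/C)C=O
F8 | step 12 | (2Z)-3-(4,4,5,5-tetramethyl-1,3,2-dioxaborolan-2-yl)but-2-enal | CC1(C)OB(OC1(C)C)/C(C)=C/C=O
F9 | step 12 | ethyl (2E,4E,6Z)-3-methyl-7-(4,4,5,5-tetramethyl-1,3,2-dioxaborolan-2-yl)octa-2,4,6-trienoate | CC1(C)OB(OC1(C)C)/C(C)=C/C=C/C(C)=C/C(=O)OCC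
F10 | step 12 | (2E,4E,6Z)-3-methyl-7-(4,4,5,5-tetramethyl-1,3,2-dioxaborolan-2-yl)octa-2,4,6-trien-1-ol | CC1(C)OB(OC1(C)C)/C(C)=C/C=C/C(C)=C/CO
F11 | step 12 | (2E,4E,6Z)-3-methyl-7-(4,4,5,5-tetramethyl-1,3,2-dioxaborolan-2-yl)octa-2,4,6-trienal | CC1(C)OB(OC1(C)C)/C(C)=C/C=C/C(C)=C/C=O
F12 | step 12 | ethyl (2E,4E,6E,8E,10Z)-2,7-dimethyl-11-(4,4,5,5-tetramethyl-1,3,2-dioxaborolan-2-yl)dodeca-2,4,6,8,10-pentaenoate | CC1(C)OB(OC1(C)C)/C(C)=C/C=C/C(C)=C/C=C/C=C(\C)C(=O)OCC
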